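**Retrosynthetic overview**

1. The route rests on the oxirane whose oxygen bridges C5′ (methyl-bearing) and C6′ (bearing the C7′=C8′ link) of the trimethylcyclohexane ring and lies anti to the C3′ hydroxyl; in the 5′,6′-deoxy compound this hydroxyl is homoallylic to the C5′=C6′ ring alkene.
2. Last ring formed: C5′–O and C6′–O are made by hydroxyl-directed oxygen transfer to the complete skeleton carrying the 3′-epimeric alcohol (syn delivery), followed by Mitsunobu inversion at C3′ (syn becomes anti), ester removal and ring-A desilylation.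
3. The butenolide C3–C8′ bond comes from Stille coupling of an α-bromo (Z)-γ-ylidenebutenolide with a (3S)-hydroxy dienylstannane.
4. The exocyclic C5=CH bond comes from vinylogous aldol addition/elimination of 3-bromofuranone with a tetraenynal built from the ring-A enol triflate by Sonogashira, Horner–Wadsworth–Emmons and Wittig reactions.
5. Ring order: both cyclohexene rings come preformed from ketoisophorone via (4R,6R)-actinol (ring A keeps C4, ring B uses the Mitsunobu-inverted benzoate), the lactone ring comes from furan-2(5H)-one, and the oxirane is closed last.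

Key step: step 18

Remark on the chemistry: the ylidenebutenolide is taken to be alkali-labile and the vinyl epoxide acid-labile, so the C3′ inversion uses chloroacetic acid (ester removable with thiourea) and the last desilylation is buffered; steps 10 to 21 are run under argon with exclusion of light.

**Route**

Step 1
Reactants: 1 ketoisophorone (2,6,6-trimethylcyclohex-2-ene-1,4-dione)
Product: 2 (6R)-2,2,6-trimethylcyclohexane-1,4-dione
Conditions: ene-reductase (old yellow enzyme type), NADP+ (cat.), glucose dehydrogenase, D-glucose, phosphate buffer pH 7, 30 °C, short reaction time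
Reagents that add atoms: none
Why: Enzymatic ene reduction of the enedione C=C bond is a standard reaction of this substrate, and hydride and proton are added across the alkene inside the chiral active site, which should set the methyl-bearing carbon as R.

Step 2
Reactants: 2 (6R)-2,2,6-trimethylcyclohexane-1,4-dione
Product: 3 (4R,6R)-4-hydroxy-2,2,6-trimethylcyclohexan-1-one (trans-actinol)
Conditions: H2, Raney Ni, MeOH, rt; minor cis isomer removed by chromatography
Reagents that add atoms: none
Why: Heterogeneous hydrogenation reduces only the unhindered C4 carbonyl (C1 is flanked by a quaternary and a tertiary carbon), and hydrogen should add mainly from the side away from the axial C2 methyl, giving the 4R alcohol trans to the C6 methyl by substrate control.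

Step 3
Reactants: 3 (4R,6R)-4-hydroxy-2,2,6-trimethylcyclohexan-1-one
Product: 4 (4R,6R)-4-(tert-butyldimethylsilyloxy)-2,2,6-trimethylcyclohexan-1-one
Conditions: TBSCl, imidazole, DMF, rt
Reagents that add atoms: tert-butyldimethylsilyl chloride, CC(C)(C)[Si](C)(C)Cl
Why: Standard silylation of a secondary alcohol, which masks the ring-A oxygen so that it cannot bind vanadium in step 18 or react in step 19.

Step 4
Reactants: 4 (4R,6R)-4-(tert-butyldimethylsilyloxy)-2,2,6-trimethylcyclohexan-1-one
Product: 5 (4R)-4-(tert-butyldimethylsilyloxy)-2,6,6-trimethylcyclohex-1-en-1-yl trifluoromethanesulfonate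
Conditions: LDA, THF, −78 °C; PhNTf2, −78 °C → rt
Reagents that add atoms: N-phenylbis(trifluoromethanesulfonimide), O=S(=O)(N(c1ccccc1)S(=O)(=O)C(F)(F)F)C(F)(F)F
Why: The ketone has a single α-hydrogen, so enolisation is regiodefined and O-triflation gives the tetrasubstituted enol triflate, the C6 stereocentre being erased on purpose while C4 is untouched.

Step 5
Reactants: 5 enol triflate; 6 (E)-3-methylpent-2-en-4-yn-1-ol
Product: 7 (2E)-5-[(4R)-4-(tert-butyldimethylsilyloxy)-2,6,6-trimethylcyclohex-1-en-1-yl]-3-methylpent-2-en-4-yn-1-ol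
Conditions: Pd(PPh3)4 (5 mol%), CuI (10 mol%), i-Pr2NH, DMF, rt → 40 °C
Reagents that add atoms: none
Why: Sonogashira coupling of a cyclohexenyl triflate with a terminal enyne tolerates the free allylic alcohol and leaves the E-alkene of 6 unchanged.

Step 6
Reactants: 7 enynol
Product: 8 (2E)-5-[(4R)-4-(tert-butyldimethylsilyloxy)-2,6,6-trimethylcyclohex-1-en-1-yl]-3-methylpent-2-en-4-ynal
Conditions: MnO2 (excess), CH2Cl2, rt
Reagents that add atoms: none
Why: Manganese dioxide oxidises the allylic alcohol chemoselectively to the enal without touching the silyl ether, the alkyne or the alkene geometry.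

Step 7
Reactants: 8 enynal; 9 triethyl 4-phosphonocrotonate
Product: 10 ethyl (2E,4E,6E)-9-[(4R)-4-(tert-butyldimethylsilyloxy)-2,6,6-trimethylcyclohex-1-en-1-yl]-7-methylnona-2,4,6-trien-8-ynoate
Conditions: 9, NaHMDS, THF, −78 °C; then 8, −78 → 0 °C
Reagents that add atoms: none
Why: Horner–Wadsworth–Emmons olefination with the stabilised vinylogous phosphonate anion should form the new C=C bond E-selectively and carries the E-geometry of the crotonate through, any Z isomer being removed by chromatography.

Step 8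
Reactants: 10 trienynoate
Product: 11 (2E,4E,6E)-9-[(4R)-4-(tert-butyldimethylsilyloxy)-2,6,6-trimethylcyclohex-1-en-1-yl]-7-methylnona-2,4,6-trien-8-yn-1-ol
Conditions: DIBAL-H (2.2 equiv), CH2Cl2, −78 °C; Rochelle salt work-up
Reagents that add atoms: none
Why: DIBAL-H reduces the conjugated ester by 1,2-addition to the allylic alcohol at low temperature and leaves the enyne and the silyl ether alone.

Step 9
Reactants: 11 trienynol
Product: 12 (2E,4E,6E)-9-[(4R)-4-(tert-butyldimethylsilyloxy)-2,6,6-trimethylcyclohex-1-en-1-yl]-7-methylnona-2,4,6-trien-8-ynal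
Conditions: MnO2 (excess), CH2Cl2, rt
Reagents that add atoms: none
Why: Allylic oxidation with manganese dioxide gives the polyenal under neutral conditions without isomerising the E-alkenes.

Step 10
Reactants: 12 trienynal; 13 2-(triphenylphosphoranylidene)propanal
Product: 14 (2E,4E,6E,8E)-11-[(4R)-4-(tert-butyldimethylsilyloxy)-2,6,6-trimethylcyclohex-1-en-1-yl]-2,9-dimethylundeca-2,4,6,8-tetraen-10-ynal
Conditions: 13 (1.3 equiv), toluene, 70 °C
Reagents that add atoms: none
Why: Wittig reaction with the formyl-stabilised ylide should give the α-methyl enal with E-geometry, and the α-branched, more conjugated product reacts more slowly than 12, which limits a second homologation.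

Step 11
Reactants: 15 furan-2(5H)-one
Product: 17 3-bromofuran-2(5H)-one, via dibromolactone 16 (not isolated)
Conditions: Br2, CH2Cl2, reflux; then Et3N, 0 °C
Reagents that add atoms: bromine, BrBr
Why: Anti addition of bromine to the alkene followed by base-induced loss of HBr (removal of the acidic α-hydrogen, expulsion of the β-bromide) is the standard bromination/dehydrobromination route to α-bromo butenolides.

Step 12
Reactants: 17 3-bromofuran-2(5H)-one; 14 tetraenynal
Product: 20 (5Z)-3-bromo-5-[(2E,4E,6E,8E)-11-[(4R)-4-(tert-butyldimethylsilyloxy)-2,6,6-trimethylcyclohex-1-en-1-yl]-2,9-dimethylundeca-2,4,6,8-tetraen-10-yn-1-ylidene]furan-2(5H)-one, via silyloxyfuran 18 (not isolated), via aldol silyl ether 19 (not isolated)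
Conditions: 17, TBSOTf, i-Pr2NEt, CH2Cl2, 0 °C; 14, −78 → 0 °C; then DBU, 0 °C → rt
Reagents that add atoms: none
Why: Vinylogous Mukaiyama aldol addition of the 2-silyloxyfuran at its C5 to the aldehyde, then E1cB loss of silanolate through the planar 2-furanolate, is the established one-pot route to γ-ylidenebutenolides, is stereoconvergent for the two transient stereocentres, and should favour the Z-alkene in which the branched chain lies next to the ring oxygen and not next to C4–H.

Step 13
Reactants: 3 (4R,6R)-4-hydroxy-2,2,6-trimethylcyclohexan-1-one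
Product: 21 (1S,5R)-3,3,5-trimethyl-4-oxocyclohexyl benzoate (benzoate of cis-actinol)
Conditions: PhCO2H, PPh3, DIAD, toluene, 0 °C → rt
Reagents that add atoms: benzoic acid, OC(=O)c1ccccc1
Why: Mitsunobu esterification proceeds by SN2 displacement of the oxyphosphonium ion by benzoate, which inverts the carbinol carbon to S and installs the ester that protects this oxygen in steps 14 and 15.

Step 14
Reactants: 21 keto benzoate
Product: 22 (1S)-3,5,5-trimethyl-4-{[(trifluoromethyl)sulfonyl]oxy}cyclohex-3-en-1-yl benzoate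
Conditions: KHMDS, THF, −78 °C; PhNTf2, −78 → 0 °C
Reagents that add atoms: N-phenylbis(trifluoromethanesulfonimide), O=S(=O)(N(c1ccccc1)S(=O)(=O)C(F)(F)F)C(F)(F)F
Why: The same regiodefined enolisation and O-triflation as in step 4, with a bulky non-nucleophilic amide base that removes the only α-hydrogen at −78 °C without attacking the benzoate, which has no α-hydrogen of its own.

Step 15
Reactants: 22 enol triflate; 23 (E)-1,2-bis(tributylstannyl)ethene
Product: 24 (1S)-3,5,5-trimethyl-4-[(E)-2-(tributylstannyl)ethenyl]cyclohex-3-en-1-yl benzoate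
Conditions: Pd(PPh3)4 (5 mol%), LiCl (3 equiv), 23 (2.5 equiv), THF, 65 °C
Reagents that add atoms: none
Why: Stille coupling of the vinyl triflate with one tin terminus of the bis-stannane, used in excess so that the second C–Sn bond remains, should give the dienylstannane with retention of the E-geometry.

Step 16
Reactants: 24 stannyl benzoate
Product: 25 (1S)-3,5,5-trimethyl-4-[(E)-2-(tributylstannyl)ethenyl]cyclohex-3-en-1-ol
Conditions: K2CO3 (cat.), MeOH, rt
Reagents that add atoms: none
Why: Base-catalysed transesterification with methanol frees the hydroxyl by acyl–oxygen cleavage, so the S configuration is kept, and the vinyl C–Sn bond is stable to carbonate in methanol.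

Step 17
Reactants: 20 bromo ylidenebutenolide; 25 hydroxy dienylstannane
Product: 26 the 5′,6′-deoxy-3′-epi compound (3R,3′S): (5Z)-5-[tetraenynylidene as in 20]-3-{(E)-2-[(4S)-4-hydroxy-2,6,6-trimethylcyclohex-1-en-1-yl]ethenyl}furan-2(5H)-one, ring-A oxygen as TBS ether
Conditions: Pd2(dba)3·CHCl3 (2.5 mol%), AsPh3 (20 mol%), NMP, rt → 40 °C
Reagents that add atoms: none
Why: Stille coupling of an α-bromo butenolide, an activated vinyl bromide, with a vinylstannane under arsine-ligand acceleration proceeds with retention at both partners and tolerates the free hydroxyl, the silyl ether and the polyene.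

Step 18
Reactants: 26 the 5′,6′-deoxy-3′-epi compound
Product: 27 the 3′-epi epoxide (3R,3′R,5′R,6′S): 5′,6′-epoxide with the oxygen cis to the 3′-hydroxyl, ring-A oxygen as TBS ether
Conditions: VO(acac)2 (10 mol%), t-BuOOH (anhydrous, in decane, 1.5 equiv), 2,6-lutidine (0.2 equiv), toluene, 0 °C → rt
Reagents that add atoms: tert-butyl hydroperoxide, CC(C)(C)OO
Why: The free C3′ hydroxyl of 26 exchanges for an alkoxide ligand on vanadium(V), tert-butyl hydroperoxide binds the same metal as an η2-peroxide, and the distal peroxide oxygen is passed within this chelate to the C5′=C6′ bond in one concerted step that makes both C–O bonds. The closest known reaction is the VO(acac)2/t-BuOOH epoxidation of cyclohex-3-en-1-ols and other homoallylic alcohols, which gives the cis epoxy alcohol. The oxirane (O, C5′, C6′) is closed by this single, intramolecularly delivered [2+1] oxygen-atom transfer onto the ring alkene, so it is fused to the cyclohexane ring and no carbon–carbon bond changes. C5′ (R) and C6′ (S) are both set by the existing C3′ stereocentre, because the tethered metal peroxide reaches only the alkene face cis to the C3′–O bond, which is pseudoaxial in the reacting half-chair. The step needs site selectivity among nine C=C bonds and one C≡C bond and face selectivity at the chosen one: the ring-A oxygen is silylated and cannot bind vanadium, no chain alkene lies within reach of a hydroxyl, undirected epoxidation by this reagent is slow, and the twisted tetrasubstituted C5′=C6′ bond is also the most electron-rich alkene. The lutidine buffer and the low temperature are there to keep the Lewis-acidic metal from opening the vinyl epoxide to a furanoid 5′,8′-oxide.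

Step 19
Reactants: 27 the 3′-epi epoxide
Product: 28 the 3′-chloroacetate (3R,3′S,5′R,6′S), ester oxygen anti to the epoxide, ring-A oxygen as TBS ether
Conditions: PPh3, DIAD, THF, 0 °C (betaine preformed); then 27 and ClCH2CO2H, 0 °C → rt
Reagents that add atoms: chloroacetic acid, OC(=O)CCl
Why: Mitsunobu inversion by SN2 attack of chloroacetate on the C3′ oxyphosphonium ion turns 3′R into 3′S so that the oxygen ends up anti to the epoxide, the epoxide oxygen lying on the side of the leaving group and so unable to participate, while pre-forming the betaine keeps free acid away from the vinyl epoxide.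

Step 20
Reactants: 28 the 3′-chloroacetate
Product: 29 ring-A TBS ether of the target (3R,3′S,5′R,6′S)
Conditions: thiourea, NaHCO3, MeOH–THF, 40 °C
Reagents that add atoms: none
Why: Thiourea is S-alkylated by the α-chloro ester and the isothiouronium group then cyclises onto the ester carbonyl (standard dechloroacetylation), which frees the alcohol with retention under nearly neutral conditions and spares the enol lactone and the hindered tetrasubstituted epoxide.

Step 21
Reactants: 29 ring-A TBS ether of the target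
Product: 30 target CNP0180336.1
Conditions: TBAF, AcOH (1:1), THF, 0 °C → rt
Reagents that add atoms: none
Why: Fluoride-mediated desilylation buffered with acetic acid removes the secondary TBS ether without strong base or strong acid, conditions under which the ylidenebutenolide and the 5′,6′-epoxide should survive.

**Compound list**

1 | ketoisophorone (2,6,6-trimethylcyclohex-2-ene-1,4-dione) | CC1=CC(=O)CC(C)(C)C1=O | starting material
2 | (6R)-2,2,6-trimethylcyclohexane-1,4-dione | C[C@@H]1CC(=O)CC(C)(C)C1=O | intermediate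
3 | (4R,6R)-4-hydroxy-2,2,6-trimethylcyclohexan-1-one | C[C@@H]1C[C@@H](O)CC(C)(C)C1=O | intermediate
4 | (4R,6R)-4-(tert-butyldimethylsilyloxy)-2,2,6-trimethylcyclohexan-1-one | C[C@@H]1C[C@@H](O[Si](C)(C)C(C)(C)C)CC(C)(C)C1=O | intermediate
5 | (4R)-4-(tert-butyldimethylsilyloxy)-2,6,6-trimethylcyclohex-1-en-1-yl trifluoromethanesulfonate | CC1=C(OS(=O)(=O)C(F)(F)F)C(C)(C)C[C@H](O[Si](C)(C)C(C)(C)C)C1 | intermediate
6 | (E)-3-methylpent-2-en-4-yn-1-ol | C#C/C(C)=C/CO | starting material
7 | (2E)-5-[(4R)-4-(tert-butyldimethylsilyloxy)-2,6,6-trimethylcyclohex-1-en-1-yl]-3-methylpent-2-en-4-yn-1-ol | CC1=C(C#C/C(C)=C/CO)C(C)(C)C[C@H](O[Si](C)(C)C(C)(C)C)C1 | intermediate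
8 | (2E)-5-[(4R)-4-(tert-butyldimethylsilyloxy)-2,6,6-trimethylcyclohex-1-en-1-yl]-3-methylpent-2-en-4-ynal | CC1=C(C#C/C(C)=C/C=O)C(C)(C)C[C@H](O[Si](C)(C)C(C)(C)C)C1 | intermediate
9 | triethyl 4-phosphonocrotonate | CCOC(=O)/C=C/CP(=O)(OCC)OCC | starting material
10 | ethyl (2E,4E,6E)-9-[(4R)-4-(tert-butyldimethylsilyloxy)-2,6,6-trimethylcyclohex-1-en-1-yl]-7-methylnona-2,4,6-trien-8-ynoate | CC1=C(C#C/C(C)=C/C=C/C=C/C(=O)OCC)C(C)(C)C[C@H](O[Si](C)(C)C(C)(C)C)C1 | intermediate
11 | (2E,4E,6E)-9-[(4R)-4-(tert-butyldimethylsilyloxy)-2,6,6-trimethylcyclohex-1-en-1-yl]-7-methylnona-2,4,6-trien-8-yn-1-ol | CC1=C(C#C/C(C)=C/C=C/C=C/CO)C(C)(C)C[C@H](O[Si](C)(C)C(C)(C)C)C1 | intermediate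
12 | (2E,4E,6E)-9-[(4R)-4-(tert-butyldimethylsilyloxy)-2,6,6-trimethylcyclohex-1-en-1-yl]-7-methylnona-2,4,6-trien-8-ynal | CC1=C(C#C/C(C)=C/C=C/C=C/C=O)C(C)(C)C[C@H](O[Si](C)(C)C(C)(C)C)C1 | intermediate
13 | 2-(triphenylphosphoranylidene)propanal | CC(C=O)=P(c1ccccc1)(c1ccccc1)c1ccccc1 | starting material
14 | (2E,4E,6E,8E)-11-[(4R)-4-(tert-butyldimethylsilyloxy)-2,6,6-trimethylcyclohex-1-en-1-yl]-2,9-dimethylundeca-2,4,6,8-tetraen-10-ynal | CC1=C(C#C/C(C)=C/C=C/C=C/C=C(C)/C=O)C(C)(C)C[C@H](O[Si](C)(C)C(C)(C)C)C1 | intermediate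
15 | furan-2(5H)-one | O=C1OCC=C1 | starting material
16 | trans-3,4-dibromodihydrofuran-2(3H)-one (racemic, formed in the flask) | O=C1OC[C@@H](Br)[C@@H]1Br | intermediate
17 | 3-bromofuran-2(5H)-one | O=C1OCC=C1Br | intermediate
18 | [(3-bromofuran-2-yl)oxy](tert-butyl)dimethylsilane (formed in the flask) | CC(C)(C)[Si](C)(C)Oc1occc1Br | intermediate
19 | 3-bromo-5-[(2E,4E,6E,8E)-1-(tert-butyldimethylsilyloxy)-11-[(4R)-4-(tert-butyldimethylsilyloxy)-2,6,6-trimethylcyclohex-1-en-1-yl]-2,9-dimethylundeca-2,4,6,8-tetraen-10-yn-1-yl]furan-2(5H)-one, diastereomer mixture at the two new centres (formed in the flask) | CC1=C(C#C/C(C)=C/C=C/C=C/C=C(C)/C(O[Si](C)(C)C(C)(C)C)C2C=C(Br)C(=O)O2)C(C)(C)C[C@H](O[Si](C)(C)C(C)(C)C)C1 | intermediate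
20 | (5Z)-3-bromo-5-[(2E,4E,6E,8E)-11-[(4R)-4-(tert-butyldimethylsilyloxy)-2,6,6-trimethylcyclohex-1-en-1-yl]-2,9-dimethylundeca-2,4,6,8-tetraen-10-yn-1-ylidene]furan-2(5H)-one | CC1=C(C#C/C(C)=C/C=C/C=C/C=C(C)/C=C2C=C(Br)C(=O)O/2)C(C)(C)C[C@H](O[Si](C)(C)C(C)(C)C)C1 | intermediate
21 | (1S,5R)-3,3,5-trimethyl-4-oxocyclohexyl benzoate | C[C@@H]1C[C@H](OC(=O)c2ccccc2)CC(C)(C)C1=O | intermediate
22 | (1S)-3,5,5-trimethyl-4-{[(trifluoromethyl)sulfonyl]oxy}cyclohex-3-en-1-yl benzoate | CC1=C(OS(=O)(=O)C(F)(F)F)C(C)(C)C[C@@H](OC(=O)c2ccccc2)C1 | intermediate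
23 | (E)-1,2-bis(tributylstannyl)ethene | CCCC[Sn](CCCC)(CCCC)/C=C/[Sn](CCCC)(CCCC)CCCC | starting material
24 | (1S)-3,5,5-trimethyl-4-[(E)-2-(tributylstannyl)ethenyl]cyclohex-3-en-1-yl benzoate | CC1=C(/C=C/[Sn](CCCC)(CCCC)CCCC)C(C)(C)C[C@@H](OC(=O)c2ccccc2)C1 | intermediate
25 | (1S)-3,5,5-trimethyl-4-[(E)-2-(tributylstannyl)ethenyl]cyclohex-3-en-1-ol | CC1=C(/C=C/[Sn](CCCC)(CCCC)CCCC)C(C)(C)C[C@@H](O)C1 | intermediate
26 | 5′,6′-deoxy-3′-epi compound (3R,3′S), free 3′-hydroxyl, ring-A TBS ether | CC1=C(C#C/C(C)=C/C=C/C=C/C=C(C)/C=C2C=C(/C=C/C3=C(C)C[C@H](O)CC3(C)C)C(=O)O/2)C(C)(C)C[C@H](O[Si](C)(C)C(C)(C)C)C1 | intermediate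
27 | 3′-epi epoxide (3R,3′R,5′R,6′S), epoxide oxygen cis to the 3′-hydroxyl, ring-A TBS ether | CC1=C(C#C/C(C)=C/C=C/C=C/C=C(C)/C=C2C=C(/C=C/[C@@]34O[C@]3(C)C[C@H](O)CC4(C)C)C(=O)O/2)C(C)(C)C[C@H](O[Si](C)(C)C(C)(C)C)C1 | intermediate
28 | 3′-chloroacetate (3R,3′S,5′R,6′S), ester oxygen trans to the epoxide, ring-A TBS ether | CC1=C(C#C/C(C)=C/C=C/C=C/C=C(C)/C=C2C=C(/C=C/[C@@]34O[C@]3(C)C[C@@H](OC(=O)CCl)CC4(C)C)C(=O)O/2)C(C)(C)C[C@H](O[Si](C)(C)C(C)(C)C)C1 | intermediate
29 | ring-A TBS ether of the target (3R,3′S,5′R,6′S) | CC1=C(C#C/C(C)=C/C=C/C=C/C=C(C)/C=C2C=C(/C=C/[C@@]34O[C@]3(C)C[C@@H](O)CC4(C)C)C(=O)O/2)C(C)(C)C[C@H](O[Si](C)(C)C(C)(C)C)C1 | intermediate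
30 | CNP0180336.1, the (3R,3′S,5′R,6′S)-diol | CC1=C(C#C/C(C)=C/C=C/C=C/C=C(C)/C=C2C=C(/C=C/[C@@]34O[C@]3(C)C[C@@H](O)CC4(C)C)C(=O)O/2)C(C)(C)C[C@H](O)C1 | target

**Step count**

Total: 21 steps. Longest linear sequence: 16 steps (steps 1–10, 12, 17–21).

**Steps most likely to fail**

Step 18. The peroxide and the metal may degrade the long polyene oxidatively, the hydroxyl may be oxidised to the ketone instead of directing, or the Lewis-acidic metal may open the new vinyl epoxide. The fallback moves the same hydroxyl-directed epoxidation to the ring-B fragment, before any polyene is present; it sets out from triflate 22 and comes back at 29. Sonogashira coupling of 22 with ethynyltrimethylsilane (Pd(PPh3)4, CuI, i-Pr2NH, DMF) should give (1S)-3,5,5-trimethyl-4-[(trimethylsilyl)ethynyl]cyclohex-3-en-1-yl benzoate F1. K2CO3 in methanol should remove both the benzoate and the C-silyl group to give (1S)-4-ethynyl-3,5,5-trimethylcyclohex-3-en-1-ol F2. VO(acac)2/t-BuOOH on this simple homoallylic alcohol should give the cis epoxy alcohol (1R,3R,6R)-6-ethynyl-1,5,5-trimethyl-7-oxabicyclo[4.1.0]heptan-3-ol F3. Mitsunobu reaction with 4-nitrobenzoic acid should give the inverted (1R,3S,6R) 4-nitrobenzoate F4, and methanolysis (K2CO3, MeOH) the trans epoxy alcohol (1R,3S,6R)-6-ethynyl-1,5,5-trimethyl-7-oxabicyclo[4.1.0]heptan-3-ol F5. Palladium-catalysed hydrostannation (Bu3SnH, PdCl2(PPh3)2, THF, 0 °C) should give the (E)-vinylstannane (1R,3S,6S)-1,5,5-trimethyl-6-[(E)-2-(tributylstannyl)ethenyl]-7-oxabicyclo[4.1.0]heptan-3-ol F6. Stille coupling of F6 with bromide 20 under the conditions of step 17 should give 29, which is desilylated as in step 21.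

Step 19. The oxyphosphonium ion may undergo E2 elimination to a ring alkene instead of substitution, or acid present in the mixture may trigger rearrangement of the vinyl epoxide. The fallback replaces the redox condensation by sulfonate displacement; it sets out from 27 and comes back at 29, so that 28 and step 20 are skipped. Mesylation (MsCl, Et3N, CH2Cl2, −20 °C) should give the 3′-methanesulfonate F7. Potassium nitrite in DMSO (rt to 40 °C) should displace it with inversion to the 3′-nitrite ester F8, which is hydrolysed on aqueous work-up to 29. If this also fails, the fragment route written under step 18 carries out the inversion on F3.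

Step 12. The E1cB elimination may give a poor Z/E ratio at the exocyclic alkene, and the polyenal may decompose under the silyl triflate. The fallback builds the lactone ring by a coupling/cyclisation in which the Z-geometry follows from the mechanism; it sets out from aldehyde 14 and comes back at 20. Homologation of 14 with lithiated trimethylsilyldiazomethane (THF, −78 °C → rt, Colvin rearrangement) should give the terminal alkyne (4R)-tert-butyldimethylsilyl ether of 4-[(3E,5E,7E,9E)-3,10-dimethyldodeca-3,5,7,9-tetraene-1,11-diyn-1-yl]-3,5,5-trimethylcyclohex-3-en-1-ol F9. Treatment of F9 with (E)-2,3-dibromoacrylic acid (Pd(PPh3)4, CuI, Et3N, MeCN, rt) should give, by Sonogashira coupling at the C3–Br bond, the (E)-2-bromo-en-4-ynoic acid F10 (not isolated). F10 should lactonise 5-exo-dig by anti addition of the carboxylate across the alkyne to give Z-configured 20.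

**Further compounds**

F1 | step 18 | (1S)-3,5,5-trimethyl-4-[(trimethylsilyl)ethynyl]cyclohex-3-en-1-yl benzoate | CC1=C(C#C[Si](C)(C)C)C(C)(C)C[C@@H](OC(=O)c2ccccc2)C1
F2 | step 18 | (1S)-4-ethynyl-3,5,5-trimethylcyclohex-3-en-1-ol | CC1=C(C#C)C(C)(C)C[C@@H](O)C1
F3 | step 18 | (1R,3R,6R)-6-ethynyl-1,5,5-trimethyl-7-oxabicyclo[4.1.0]heptan-3-ol (epoxide cis to hydroxyl) | C#C[C@@]12O[C@]1(C)C[C@H](O)CC2(C)C
F4 | step 18 | (1R,3S,6R)-6-ethynyl-1,5,5-trimethyl-7-oxabicyclo[4.1.0]heptan-3-yl 4-nitrobenzoate | C#C[C@@]12O[C@]1(C)C[C@@H](OC(=O)c3ccc(cc3)[N+](=O)[O-])CC2(C)C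
F5 | step 18 | (1R,3S,6R)-6-ethynyl-1,5,5-trimethyl-7-oxabicyclo[4.1.0]heptan-3-ol (epoxide trans to hydroxyl) | C#C[C@@]12O[C@]1(C)C[C@@H](O)CC2(C)C
F6 | step 18 | (1R,3S,6S)-1,5,5-trimethyl-6-[(E)-2-(tributylstannyl)ethenyl]-7-oxabicyclo[4.1.0]heptan-3-ol | CCCC[Sn](CCCC)(CCCC)/C=C/[C@@]12O[C@]1(C)C[C@@H](O)CC2(C)C
F7 | step 19 | 3′-methanesulfonate of 27 (3R,3′R,5′R,6′S) | CC1=C(C#C/C(C)=C/C=C/C=C/C=C(C)/C=C2C=C(/C=C/[C@@]34O[C@]3(C)C[C@H](OS(C)(=O)=O)CC4(C)C)C(=O)O/2)C(C)(C)C[C@H](O[Si](C)(C)C(C)(C)C)C1
F8 | step 19 | 3′-nitrite ester with inverted C3′ (3R,3′S,5′R,6′S) | CC1=C(C#C/C(C)=C/C=C/C=C/C=C(C)/C=C2C=C(/C=C/[C@@]34O[C@]3(C)C[C@@H](ON=O)CC4(C)C)C(=O)O/2)C(C)(C)C[C@H](O[Si](C)(C)C(C)(C)C)C1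
F9 | step 12 | tert-butyl{[(1R)-4-[(3E,5E,7E,9E)-3,10-dimethyldodeca-3,5,7,9-tetraene-1,11-diyn-1-yl]-3,5,5-trimethylcyclohex-3-en-1-yl]oxy}dimethylsilane | CC1=C(C#C/C(C)=C/C=C/C=C/C=C(C)/C#C)C(C)(C)C[C@H](O[Si](C)(C)C(C)(C)C)C1
F10 | step 12 | (2E)-2-bromo-pent-2-en-4-ynoic acid carrying the chain of F9 at C5 (carboxyl and alkynyl cis) | CC1=C(C#C/C(C)=C/C=C/C=C/C=C(C)/C#C/C=C(/Br)C(=O)O)C(C)(C)C[C@H](O[Si](C)(C)C(C)(C)C)C1
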